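The cyclohexene ring is numbered C1 (OMe), C2 (=CH), C3 (alkene carbon bearing C7H2OBz), C4 (OH), C5 (OBz) and C6 (OH). C7, C3 and the cis oxygens on C4 and C5 correspond to the carboxyl carbon and the ipso, ortho and meta positions of a benzoate, so the carbon skeleton is disconnected to methyl benzoate. One enzymatic arene cis-dihydroxylation makes the C4–O and C5–O bonds, fixes both stereocentres in one enantiomeric series and leaves a cyclohexadiene whose C1=C6 alkene is later osmylated from the opposite face. The precursor is commercial methyl benzoate itself, with no prior steps.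

Key step: step 1

Remarks on the chemistry:
- The ring numbering of the target is kept for every intermediate; O1, O4, O5 and O6 sit on the ring carbons and O7 on C7.
- The dioxygenase diol is taken as the (5S,6R) enantiomer. Its two oxygens become O5 and O4 of the target and lie on the ring face opposite O1 and O6 (cis, trans, cis for O4–O5–O6–O1).
- Numbers are given to the substrate chain and to the bought building blocks whose atoms stay in the target. Other reagents are given by name and SMILES.

Step 1
Reactants: 1 methyl benzoate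
Product: 2 methyl (5S,6R)-5,6-dihydroxycyclohexa-1,3-diene-1-carboxylate
Conditions: E. coli JM109(pDTG601A) whole cells expressing toluene dioxygenase, IPTG, glucose feed, air, pH 7, 30 °C; EtOAc extraction of the neutral broth
Reagents that add atoms: dioxygen, O=O
Why: The non-haem iron dioxygenase binds the arene beside its mononuclear iron centre, activates O2 with two electrons relayed from NADH through the reductase and ferredoxin components, and delivers both oxygen atoms to one face of two adjacent ring carbons, so the C4–O and C5–O bonds form as a cis pair and the other four ring carbons remain as a 1,3-diene. The closest known reaction type is the toluene dioxygenase cis-dihydroxylation of monosubstituted benzenes (halobenzenes, toluene, benzoate esters) in recombinant whole cells. No ring is closed. Both new stereocentres (C6 R and C5 S of the diol, which are C4 and C5 of the target) are set by the enzyme active site and should arise as a single enantiomer. The step needs ortho,meta attack, not ipso,ortho or meta,para attack, and one enantioface; both follow from the fixed orientation of a monosubstituted arene in the binding pocket, and the ester is untouched at neutral pH. The diol should be kept away from acid and used at once, since loss of water would return it to a phenol.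

Step 2
Reactants: 2 methyl (5S,6R)-5,6-dihydroxycyclohexa-1,3-diene-1-carboxylate
Product: 3 methyl (3aR,7aS)-2,2-dimethyl-3a,7a-dihydro-1,3-benzodioxole-4-carboxylate
Conditions: 2,2-dimethoxypropane, p-TsOH·H2O (cat.), acetone, 0 °C → rt; Et3N quench
Reagents that add atoms: 2,2-dimethoxypropane, COC(C)(C)OC
Why: Acid-catalysed transacetalisation (acetonide formation) ties the cis-4,5-diol into a five-membered dioxolane, creates no stereocentre, blocks rearomatisation by dehydration and places a methyl group over the diol face of the diene.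

Step 3
Reactants: 3 methyl (3aR,7aS)-2,2-dimethyl-3a,7a-dihydro-1,3-benzodioxole-4-carboxylate
Product: 4 methyl (3aR,6R,7R,7aS)-6,7-dihydroxy-2,2-dimethyl-3a,6,7,7a-tetrahydro-1,3-benzodioxole-4-carboxylate
Conditions: OsO4 (2 mol%), NMO (1.3 equiv), acetone/H2O (4:1), 0 °C → rt; aq. NaHSO3
Reagents that add atoms: osmium tetroxide (catalytic oxygen carrier), O=[Os](=O)(=O)=O; N-methylmorpholine N-oxide, C[N+]1([O-])CCOCC1; water, O
Why: Catalytic OsO4/NMO cis-dihydroxylation ([3+2] osmate ester formation, then hydrolysis) should attack the C1=C6 alkene, the one not directly deactivated by the ester, from the face opposite the acetonide, so O1 and O6 arrive cis to each other and anti to O4/O5 and the C1 and C6 stereocentres are set by substrate control.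

Step 4
Reactants: 4 methyl (3aR,6R,7R,7aS)-6,7-dihydroxy-2,2-dimethyl-3a,6,7,7a-tetrahydro-1,3-benzodioxole-4-carboxylate; 5 trimethyloxonium tetrafluoroborate
Product: 6 methyl (3aR,6R,7R,7aS)-7-hydroxy-6-methoxy-2,2-dimethyl-3a,6,7,7a-tetrahydro-1,3-benzodioxole-4-carboxylate
Conditions: Me3OBF4 (1.05 equiv), 1,8-bis(dimethylamino)naphthalene (1.5 equiv), 4 Å MS, CH2Cl2, 0 °C → rt
Reagents that add atoms: trimethyloxonium tetrafluoroborate, C[O+](C)C.F[B-](F)(F)F
Why: O-Alkylation of a neutral alcohol by a trialkyloxonium ion with a hindered amine as proton acceptor is governed by nucleophilicity and access, and O1–H (allylic, one neighbouring C–O bond, an sp2 CH on its other side) should react ahead of O6–H (wedged between C1–O and the acetonide C5–O and inductively deactivated by both), so one equivalent should give the 1-O-methyl ether without touching a stereocentre, the ester or the acetonide.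

Step 5
Reactants: 6 methyl (3aR,6R,7R,7aS)-7-hydroxy-6-methoxy-2,2-dimethyl-3a,6,7,7a-tetrahydro-1,3-benzodioxole-4-carboxylate
Product: 7 methyl (3aR,6R,7R,7aR)-6-methoxy-2,2-dimethyl-7-[(triisopropylsilyl)oxy]-3a,6,7,7a-tetrahydro-1,3-benzodioxole-4-carboxylate
Conditions: TIPSOTf (1.5 equiv), 2,6-lutidine (3 equiv), CH2Cl2, 0 °C → rt
Reagents that add atoms: triisopropylsilyl trifluoromethanesulfonate, CC(C)[Si](C(C)C)(C(C)C)OS(=O)(=O)C(F)(F)F
Why: Silyl triflate/2,6-lutidine silylation is the standard way to cap a hindered secondary alcohol, and the triisopropylsilyl ether is chosen because it should survive the aqueous acid of step 7, resist 1,2-silyl migration under the tin conditions of step 8 and still be cleaved by fluoride in step 9.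

Step 6
Reactants: 7 methyl (3aR,6R,7R,7aR)-6-methoxy-2,2-dimethyl-7-[(triisopropylsilyl)oxy]-3a,6,7,7a-tetrahydro-1,3-benzodioxole-4-carboxylate
Product: 8 [(3aR,6R,7R,7aR)-6-methoxy-2,2-dimethyl-7-[(triisopropylsilyl)oxy]-3a,6,7,7a-tetrahydro-1,3-benzodioxol-4-yl]methanol
Conditions: i-Bu2AlH (2.5 equiv), CH2Cl2, −78 °C; aq. KNaC4H4O6 (potassium sodium tartrate)
Reagents that add atoms: none
Why: Low-temperature i-Bu2AlH reduction of an α,β-unsaturated ester proceeds by two 1,2-hydride additions to the primary allylic alcohol (C7–OH) without conjugate reduction, and the ethers, the acetonide and the silyl ether are inert.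

Step 7
Reactants: 8 [(3aR,6R,7R,7aR)-6-methoxy-2,2-dimethyl-7-[(triisopropylsilyl)oxy]-3a,6,7,7a-tetrahydro-1,3-benzodioxol-4-yl]methanol
Product: 9 (1R,2R,5R,6S)-3-(hydroxymethyl)-5-methoxy-6-[(triisopropylsilyl)oxy]cyclohex-3-ene-1,2-diol
Conditions: AcOH/H2O (4:1), 50 °C
Reagents that add atoms: none
Why: Acid-catalysed hydrolysis of the isopropylidene acetal frees O4–H and O5–H, while the triisopropylsilyl and methyl ethers are stable to aqueous acetic acid and the oxygen-flanked allylic positions should not ionise.

Step 8
Reactants: 9 (1R,2R,5R,6S)-3-(hydroxymethyl)-5-methoxy-6-[(triisopropylsilyl)oxy]cyclohex-3-ene-1,2-diol; 10 benzoyl chloride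
Product: 12 (1R,2R,5R,6R)-3-[(benzoyloxy)methyl]-2-hydroxy-5-methoxy-6-[(triisopropylsilyl)oxy]cyclohex-3-en-1-yl benzoate, via 4,5-O-dibutylstannylene acetal 11 (not isolated)
Conditions: Bu2SnO (2.2 equiv), toluene, reflux with azeotropic removal of water; then BzCl (2.1 equiv), toluene, 0 °C → rt
Reagents that add atoms: benzoyl chloride, O=C(Cl)c1ccccc1
Why: Stannylene-acetal-directed regioselective acylation: the cis-4,5-diol should form a five-membered dibutylstannylene in which the equatorial O5 is the activated oxygen while O4 is pseudo-axial and crowded by the C3 substituent, and the primary O7 is the most accessible remaining hydroxyl, so two equivalents of benzoyl chloride should give the 5,7-dibenzoate with O4–H free, the pattern known as 3,6-di-O-benzoylation of galactopyranosides (the triol is a carba-analogue of a 2-O-protected α-galactoside).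

Step 9
Reactants: 12 (1R,2R,5R,6R)-3-[(benzoyloxy)methyl]-2-hydroxy-5-methoxy-6-[(triisopropylsilyl)oxy]cyclohex-3-en-1-yl benzoate
Product: 13 (1R,2R,5R,6R)-3-[(benzoyloxy)methyl]-2,6-dihydroxy-5-methoxycyclohex-3-en-1-yl benzoate
Conditions: HF·pyridine, pyridine/THF, 0 °C → rt
Reagents that add atoms: none
Why: Fluoride-driven Si–O cleavage with pyridine-buffered HF removes the silyl ether under weakly acidic conditions in which the benzoates should neither hydrolyse nor migrate to the neighbouring O4 and O6 hydroxyls, and no stereocentre is involved.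

Compound list
1 | methyl benzoate | COC(=O)c1ccccc1 | starting material
2 | methyl (5S,6R)-5,6-dihydroxycyclohexa-1,3-diene-1-carboxylate | COC(=O)C1=CC=C[C@H](O)[C@@H]1O | intermediate
3 | methyl (3aR,7aS)-2,2-dimethyl-3a,7a-dihydro-1,3-benzodioxole-4-carboxylate | COC(=O)C1=CC=C[C@@H]2OC(C)(C)O[C@H]12 | intermediate
4 | methyl (3aR,6R,7R,7aS)-6,7-dihydroxy-2,2-dimethyl-3a,6,7,7a-tetrahydro-1,3-benzodioxole-4-carboxylate | O[C@@H]1C=C(C(=O)OC)[C@@H](OC2(C)C)[C@@H](O2)[C@@H]1O | intermediate
5 | trimethyloxonium tetrafluoroborate | C[O+](C)C.F[B-](F)(F)F | starting material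
6 | methyl (3aR,6R,7R,7aS)-7-hydroxy-6-methoxy-2,2-dimethyl-3a,6,7,7a-tetrahydro-1,3-benzodioxole-4-carboxylate | CO[C@@H]1C=C(C(=O)OC)[C@@H](OC2(C)C)[C@@H](O2)[C@@H]1O | intermediate
7 | methyl (3aR,6R,7R,7aR)-6-methoxy-2,2-dimethyl-7-[(triisopropylsilyl)oxy]-3a,6,7,7a-tetrahydro-1,3-benzodioxole-4-carboxylate | CO[C@@H]1C=C(C(=O)OC)[C@@H](OC2(C)C)[C@@H](O2)[C@@H]1O[Si](C(C)C)(C(C)C)C(C)C | intermediate
8 | [(3aR,6R,7R,7aR)-6-methoxy-2,2-dimethyl-7-[(triisopropylsilyl)oxy]-3a,6,7,7a-tetrahydro-1,3-benzodioxol-4-yl]methanol | CO[C@@H]1C=C(CO)[C@@H](OC2(C)C)[C@@H](O2)[C@@H]1O[Si](C(C)C)(C(C)C)C(C)C | intermediate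
9 | (1R,2R,5R,6S)-3-(hydroxymethyl)-5-methoxy-6-[(triisopropylsilyl)oxy]cyclohex-3-ene-1,2-diol | CO[C@@H]1C=C(CO)[C@@H](O)[C@@H](O)[C@@H]1O[Si](C(C)C)(C(C)C)C(C)C | intermediate
10 | benzoyl chloride | O=C(Cl)c1ccccc1 | starting material
11 | 4,5-O-dibutylstannylene acetal of 9 (2,2-dibutyl-1,3,2-dioxastannolane across O4 and O5, all other centres as in 9, formed in the flask) | CO[C@@H]1C=C(CO)[C@@H](O[Sn]2(CCCC)CCCC)[C@@H](O2)[C@@H]1O[Si](C(C)C)(C(C)C)C(C)C | intermediate
12 | (1R,2R,5R,6R)-3-[(benzoyloxy)methyl]-2-hydroxy-5-methoxy-6-[(triisopropylsilyl)oxy]cyclohex-3-en-1-yl benzoate | CO[C@@H]1C=C(COC(=O)c2ccccc2)[C@@H](O)[C@@H](OC(=O)c2ccccc2)[C@@H]1O[Si](C(C)C)(C(C)C)C(C)C | intermediate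
13 | (1R,2R,5R,6R)-3-[(benzoyloxy)methyl]-2,6-dihydroxy-5-methoxycyclohex-3-en-1-yl benzoate (target numbering 1R,4R,5R,6R) | CO[C@@H]1C=C(COC(=O)c2ccccc2)[C@@H](O)[C@@H](OC(=O)c2ccccc2)[C@@H]1O | target

Total step count: 9. Longest linear sequence: 9 steps (1 → 13); the route is fully linear, and 5 and 10 are bought.

Steps most likely to fail

1. Step 4, methylation of O1 in the presence of O6–H. The risk is poor discrimination between the two secondary hydroxyls, together with over-methylation to the 1,6-dimethyl ether. The fallback forms the C1–O1 bond at carbon instead of alkylating oxygen.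
   - It sets out from 3. Epoxidation of the C1=C6 alkene with mCPBA (NaHCO3, CH2Cl2, 0 °C), again anti to the acetonide, should give the anti 1,6-epoxide F1.
   - Zerovalent-palladium-catalysed methanolysis [Pd(PPh3)4 (5 mol%), MeOH, Et3B (cat.), THF, rt] should then ionise C1–O with inversion to a π-allyl complex spanning C1–C3 (Tsuji–Trost type). The boron-bound O6 alkoxide delivers methoxide back to C1 on the face away from palladium, since C3 is fully substituted.
   - Net retention should give the cis 1-OMe/6-OH compound 6, where the route is rejoined with the same step count.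

2. Step 8, dibenzoylation of O7 and O5 with O4–H left free. The risk is acylation of the allylic O4, slow reaction at O5 next to the bulky silyl ether, or tin-promoted benzoyl migration from O5 to O4 within the cis-diol. The fallback blocks O4 covalently.
   - It sets out from 9. t-Bu2Si(OTf)2/2,6-lutidine (CH2Cl2, 0 °C) should bridge the 1,3-related O7 and O4 as the six-membered 4,7-O-di-tert-butylsilylene F2, because this reagent strongly prefers 1,3-diols to cis-1,2-diols. O5–H is then the only free hydroxyl.
   - 10 with pyridine/DMAP should give the silylene 5-O-benzoate F3.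
   - HF·pyridine should remove both silicon groups to the 5-O-benzoyl triol F4.
   - 10 (1.05 equiv, 2,4,6-collidine, CH2Cl2, −40 °C) should esterify only the primary O7–H, rejoining the route at 13.

3. Step 7, acetonide hydrolysis beside the silyl ether. The risk is incomplete acetal cleavage under conditions mild enough to keep the O6 silyl ether, or partial silyl loss and allylic ionisation when the acid is strengthened. The fallback drops the silyl group altogether.
   - It sets out from 6 with O6–H left free. i-Bu2AlH reduction (CH2Cl2, −78 °C) should give the acetonide diol F5.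
   - Aqueous trifluoroacetic acid in THF, with no silyl ether to preserve, should give the tetraol F6.
   - Bu2SnO (toluene, reflux) followed by two equivalents of 10 should benzoylate O7 and the equatorial O5 of the cis-4,5-stannylene, as in the 3,6-di-O-benzoylation of unprotected α-galactopyranosides. This rejoins the route at 13 two steps shorter, at the price of O6–H as an extra competitor.

Further compounds
F1 | step 4 | methyl 1,6-epoxy-4,5-(isopropylidenedioxy)cyclohex-2-ene-3-carboxylate (target numbering), oxirane on the face opposite the acetonide | O1[C@@H]2C=C(C(=O)OC)[C@@H](OC3(C)C)[C@@H](O3)[C@H]12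
F2 | step 8 | 4,7-O-di-tert-butylsilylene derivative of 9 (O5–H free, O6 triisopropylsilyl ether, centres as in 9) | CO[C@@H]1C=C(CO[Si]2(C(C)(C)C)C(C)(C)C)[C@@H](O2)[C@@H](O)[C@@H]1O[Si](C(C)C)(C(C)C)C(C)C
F3 | step 8 | 5-O-benzoate of F2 | CO[C@@H]1C=C(CO[Si]2(C(C)(C)C)C(C)(C)C)[C@@H](O2)[C@@H](OC(=O)c3ccccc3)[C@@H]1O[Si](C(C)C)(C(C)C)C(C)C
F4 | step 8 | (1R,2R,5R,6R)-2,6-dihydroxy-3-(hydroxymethyl)-5-methoxycyclohex-3-en-1-yl benzoate | CO[C@@H]1C=C(CO)[C@@H](O)[C@@H](OC(=O)c2ccccc2)[C@@H]1O
F5 | step 7 | [(3aR,6R,7R,7aS)-7-hydroxy-6-methoxy-2,2-dimethyl-3a,6,7,7a-tetrahydro-1,3-benzodioxol-4-yl]methanol | CO[C@@H]1C=C(CO)[C@@H](OC2(C)C)[C@@H](O2)[C@@H]1O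
F6 | step 7 | (1S,2R,3R,6R)-4-(hydroxymethyl)-6-methoxycyclohex-4-ene-1,2,3-triol | CO[C@@H]1C=C(CO)[C@@H](O)[C@@H](O)[C@@H]1O
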